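Four questions stand on this flask, and I want one count to carry them.

| setting | epsilon | delta | flask |
|---|---|---|---|
| starting complex | 0.050 M | 0.025 M | 0.050 M |
| incoming ligand | 1 equiv | 1 equiv | 1.00 equiv |
| temperature | 25 °C | 25 °C | 25 °C |
| remark | the very flask that is asked about, followed so far | run made earlier |  |
| time |  |  | 4.0 min |

| run | time / min | complex with two exchanged / % | starting complex / % |
|---|---|---|---|
| epsilon | 0.667 | 37.4 | 35.7 |
| epsilon | 1.33 | 40.3 | 29.4 |
| epsilon | 2.00 | 39.0 | 27.1 |
| epsilon | 2.50 | 40.2 | 25.1 |
| delta | 0.333 | 22.2 | 52.4 |
| delta | 1.00 | 36.5 | 35.0 |
| delta | 2.00 | 39.2 | 30.6 |
| delta | 3.00 | 39.8 | 31.0 |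

(standard deviation of a reading: 1 percentage point)

- summer: at 4.0 min take out 90% of the complex with two exchanged then present, then wait 4.0 min
- noon: at 4.0 min raise the temperature by 25 K, then wait 4.0 min
- dawn: change nothing and wait 4.0 min more
- winter: at 4.0 min add incoming ligand, 50.0% of the amount charged, then wait 4.0 min

* complex with two exchanged, in percent of the starting complex first charged, at 4.0 min
* which option adds most complex with two exchanged ("none" when 2 percentage points or less is all one gets) (summer / noon / dawn / winter / none)
* complex with two exchanged present, with what was taken out counted in, in percent of the starting complex first charged, after noon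
* complex with two exchanged present, with what was taken out counted in, in percent of the starting complex first charged, after dawn

- complex with two exchanged that was removed still counts
- additions bring no volume worth counting

I start with the complex with two exchanged. The epsilon run reads 37.4% at 0.667 min, and the delta run, at half the concentration, reads 36.5% at 1.00 min, so the dilute run rises more slowly. The level where it stops shows no such difference: the readings from 1.33 min on in epsilon and from 2.00 min on in delta average 39.7%, give or take 0.45 percentage points.

A level that ignores concentration looks like a count, so I count c(incoming ligand). Each complex with two exchanged holds two ligands, so the plateau has taken 79.4% of the charge. That leaves 20.6%, and this I name the spare ligand, the share of charged ligand not held in complex with two exchanged. I expect it to sit in complex with one exchanged, one ligand each.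

This flask has epsilon's charges, and 4.0 min comes later than 1.33 min, so I commit to 39.7% now. Waiting and heating bring no ligand, so I keep 39.7% for dawn and noon, and summer brings none either. Winter adds 50.0% of ligand, and by this count, with the spare ligand, I estimate that it allows a gain of up to 35 points, more than the margin of 2 points, so I choose winter.

The weak link is that I never see the ligand, so the stop might be a balance instead. But from 1.33 min to 2.50 min epsilon's starting complex falls by 4.3 points while the product reads 40.3% and then 40.2%, and a balance between them takes the product down too.

The forecast gives 40% (38.5% to 41.5%), winter as the best option, 40% after noon (35% to 46%) and 40.3% after dawn (38.5% to 42.5%), holding that “fresh ligand restarts formation”.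

The flask gives 39.2% now, 39.2% after noon and 39.2% after dawn, and winter adds 33 points.

    starting complex + incoming ligand → leaving ligand + complex with one exchanged (k = 2.02 L mol⁻¹ s⁻¹, Ea = 37.0 kJ mol⁻¹)
    complex with one exchanged + incoming ligand → leaving ligand + complex with two exchanged (k = 4.17 L mol⁻¹ s⁻¹, Ea = 58.0 kJ mol⁻¹)
    2 starting complex → homo dimer (k = 0.0646 L mol⁻¹ s⁻¹, Ea = 57.0 kJ mol⁻¹)
    (constants at 25 °C)

In the flask, incoming ligand, the limiting reagent, stands at 0% of its charge at 4.00 min. By 0.400 min the second exchange has 87% of its turnover up to the asked time behind it, and the path to homo dimer 31%. The spare ligand of 20.6% compares with 21.6% of complex with one exchanged in the flask, and winter's 33 points stays under the 35 points allowed. In the neighbour flask with 0.250 equiv of incoming ligand, the spare ligand comes to 15.8% of the starting complex charged, and complex with one exchanged stands at 15.8%.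

(The readings were generated by integration with constants of no real substance, noise included.)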